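**Retrosynthetic overview** (rings lettered A–E from the 3,5-dihydroxyphenyl end)

1. The target is the free polyphenol of octamethyl ether 22; the last step is a global O-demethylation of rings A–D.
2. The strategy rests on ring E, a 2,4,6-trihydroxyphenyl ring whose C-1 carries the ether oxygen from ring D. C-1 with that oxygen maps onto the ArO–CH2 terminus (C-6) of a methyl 3,5-dioxohexanoate, and the three C–OH carbons map onto the ester and the two ketone carbons. An intramolecular Claisen condensation forms the ring E C-1–C-2 bond (chain C-6 to C-1).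
3. The triketide 20 comes from the ABCD mono-phenol 15 by O-alkylation with methyl bromoacetate and acylation of the methyl acetoacetate dianion.
4. The ABCD tetramer is assembled from arene building blocks through three diaryl ether bonds. B–C is made by SNAr of bromophenol 4 on fluoroaldehyde 3, C–D by Ullmann coupling of bromide 5 with phenol 9, and A–B by Ullmann coupling after Dakin unmasking of the flanked ring-B hydroxyl.
5. Rings A–D are bought as benzenes; ring E is the only ring formed, and it is formed last.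

Key step: step 11

Remark: the target has no stereogenic element, so the route needs no stereocontrol. "ArO" below means the ABCD aryloxy group of phenol 15.

**Step 1**
Reactants: 1 1-fluoro-3,5-dimethoxybenzene
Product: 3 2-fluoro-4,6-dimethoxybenzaldehyde, via aryl iminium chloride 2 (not isolated)
Conditions: POCl3, DMF, 0 → 70 °C; then H2O, 50 °C
Reagents that add atoms: N,N-dimethylformamide CN(C)C=O (formyl carbon); water O (carbonyl oxygen)
Why: Vilsmeier–Haack formylation should go mainly at C-2, which is ortho/para to both methoxy groups and less crowded than C-4 between them; the iminium salt 2 is hydrolysed on work-up and the minor 4-fluoro-2,6-dimethoxy isomer should be removable by crystallisation.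

**Step 2**
Reactants: 3 2-fluoro-4,6-dimethoxybenzaldehyde; 4 4-bromo-2,6-dimethoxyphenol
Product: 5 2-(4-bromo-2,6-dimethoxyphenoxy)-4,6-dimethoxybenzaldehyde
Conditions: Cs2CO3, DMSO, 110 °C, Ar
Reagents that add atoms: none
Why: SNAr in which the ortho-formyl group takes up the charge of the Meisenheimer adduct while both methoxy groups are meta to the reacting carbon; the aryl bromide of 4 is inert without a metal and is kept as the handle for ring D.

**Step 3**
Reactants: 6 2-hydroxy-4,6-dimethoxybenzaldehyde
Product: 7 2-(benzyloxy)-4,6-dimethoxybenzaldehyde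
Conditions: BnBr, K2CO3, DMF, 60 °C
Reagents that add atoms: benzyl bromide BrCc1ccccc1
Why: Williamson etherification of the chelated phenol, which masks the oxygen that later becomes the alkylation site of ring D.

**Step 4**
Reactants: 7 2-(benzyloxy)-4,6-dimethoxybenzaldehyde
Product: 9 2-(benzyloxy)-4,6-dimethoxyphenol, via aryl formate 8 (not isolated)
Conditions: mCPBA, CH2Cl2, 0 °C → rt; then K2CO3 (cat.), MeOH, rt, Ar
Reagents that add atoms: mCPBA OOC(=O)c1cccc(Cl)c1
Why: Dakin-type Baeyer–Villiger oxidation, in which the electron-rich trioxygenated aryl group migrates in preference to hydrogen, and the formate is cleaved by methanolysis.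

**Step 5**
Reactants: 5 2-(4-bromo-2,6-dimethoxyphenoxy)-4,6-dimethoxybenzaldehyde; 9 2-(benzyloxy)-4,6-dimethoxyphenol
Product: 10 2-{4-[2-(benzyloxy)-4,6-dimethoxyphenoxy]-2,6-dimethoxyphenoxy}-4,6-dimethoxybenzaldehyde
Conditions: CuI (cat.), picolinic acid (cat.), K3PO4, DMSO, 95 °C, Ar
Reagents that add atoms: none
Why: Ullmann diaryl ether coupling of a 2,6-dialkoxyphenol with an aryl bromide flanked by two hydrogens, under ligand conditions suited to hindered phenols; the non-enolisable aldehyde should survive.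

**Step 6**
Reactants: 10 2-{4-[2-(benzyloxy)-4,6-dimethoxyphenoxy]-2,6-dimethoxyphenoxy}-4,6-dimethoxybenzaldehyde
Product: 12 2-{4-[2-(benzyloxy)-4,6-dimethoxyphenoxy]-2,6-dimethoxyphenoxy}-4,6-dimethoxyphenol, via aryl formate 11 (not isolated)
Conditions: mCPBA, CH2Cl2, 0 °C → rt; then K2CO3 (cat.), MeOH, rt, Ar
Reagents that add atoms: mCPBA OOC(=O)c1cccc(Cl)c1
Why: Dakin-type Baeyer–Villiger oxidation converts the formyl group that activated step 2 into the flanked ring-B hydroxyl, again by migration of the electron-rich aryl group.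

**Step 7**
Reactants: 12 2-{4-[2-(benzyloxy)-4,6-dimethoxyphenoxy]-2,6-dimethoxyphenoxy}-4,6-dimethoxyphenol; 13 1-iodo-3,5-dimethoxybenzene
Product: 14 1-(benzyloxy)-2-{4-[2-(3,5-dimethoxyphenoxy)-3,5-dimethoxyphenoxy]-3,5-dimethoxyphenoxy}-3,5-dimethoxybenzene
Conditions: CuI (cat.), picolinic acid (cat.), K3PO4, DMSO, 95 °C, Ar
Reagents that add atoms: none
Why: Ullmann diaryl ether coupling of the hindered phenol with an unhindered aryl iodide; no other halide or free phenol is present at this stage.

**Step 8**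
Reactants: 14 ABCD benzyl ether
Product: 15 2-{4-[2-(3,5-dimethoxyphenoxy)-3,5-dimethoxyphenoxy]-3,5-dimethoxyphenoxy}-3,5-dimethoxyphenol (ArOH)
Conditions: H2 (1 atm), 10% Pd/C, EtOAc–MeOH, rt
Reagents that add atoms: none
Why: Hydrogenolysis of the benzyl ether; aryl methyl ethers and diaryl ethers are stable and no halogen remains.

**Step 9**
Reactants: 15 ArOH; 16 methyl bromoacetate
Product: 17 methyl 2-(ArO)acetate
Conditions: K2CO3, acetone, reflux
Reagents that add atoms: none
Why: Williamson alkylation of the phenoxide at a reactive sp3 carbon; this makes the C–O bond that becomes the ring D–ring E ether.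

**Step 10**
Reactants: 17 methyl 2-(ArO)acetate; 18 methyl acetoacetate
Product: 20 methyl 6-(ArO)-3,5-dioxohexanoate, via acetoacetate dianion 19 (not isolated)
Conditions: 18 (2.5 equiv), NaH, THF, 0 °C; n-BuLi, 0 °C; then 17, 0 °C → rt; AcOH, −20 °C; used without delay
Reagents that add atoms: none
Why: Claisen acylation of the acetoacetate dianion at its terminal (γ) carbon by the activated α-aryloxy ester; excess dianion is used because the diketo ester product is deprotonated as it forms, which also prevents over-addition.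

**Step 11**
Reactants: 20 methyl 6-(ArO)-3,5-dioxohexanoate
Product: 22 2-(ArO)benzene-1,3,5-triol (pentamer with free ring E), via 2-(ArO)cyclohexane-1,3,5-trione 21 (not isolated)
Conditions: t-BuOK (5 equiv), THF, 0 → 60 °C, Ar; then degassed 1 M HCl, 0 °C
Reagents that add atoms: none
Why: Intramolecular Claisen (Dieckmann-type) condensation: excess t-BuOK converts 20 into its polyenolate, and the carbanion at C-6, the only α-position left and acidified by the C-5 carbonyl and the aryloxy oxygen, adds to the ester carbon C-1; loss of methoxide gives trione 21, which enolises three times to aromatic ring E and is held as its phenoxide, so the C–C bond formation is not reversed. The closest known reaction type is the base-mediated Claisen cyclisation of 3,5-dioxoalkanoate esters to phloroglucinols, the laboratory counterpart of ring closure by type III polyketide synthases. The six-membered ring closes in a favoured 6-(enolendo)-exo-trig mode, with the C-5/C-6 enolate inside the new ring and the ester C=O exocyclic. No stereocentre is formed. The step needs C-acylation at C-6 to win over O-acylation by the C-5 enolate oxygen, which would give the 6-(aryloxymethyl)-4-hydroxy-2-pyrone; aprotic, strongly basic conditions are chosen because lactonisation should stay reversible through the methoxide set free, whereas only the carbocyclic path ends in an aromatic sink. The crowded aryl–oxygen bond between rings D and E already exists from step 9, so no substitution at a doubly flanked aromatic carbon is required.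

**Step 12**
Reactants: 22 2-(ArO)benzene-1,3,5-triol
Product: 24 target pentamer (CNP0018313.0), via undeca(dibromoboryl) ether 23 (not isolated)
Conditions: BBr3 (excess), CH2Cl2, −78 °C → rt, Ar; then H2O, 0 °C
Reagents that add atoms: none
Why: Lewis-acid ether cleavage, in which bromide attacks the methyl carbon of each boron-complexed aryl methyl ether; the diaryl ether bonds offer no sp3 carbon and should survive, and the aryl borates are hydrolysed on work-up.

**Compound list**

1 | 1-fluoro-3,5-dimethoxybenzene | COc1cc(F)cc(OC)c1 | starting material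
2 | (2-fluoro-4,6-dimethoxybenzylidene)dimethyliminium chloride | COc1cc(OC)c(C=[N+](C)C)c(F)c1.[Cl-] | intermediate
3 | 2-fluoro-4,6-dimethoxybenzaldehyde | COc1cc(OC)c(C=O)c(F)c1 | intermediate
4 | 4-bromo-2,6-dimethoxyphenol | COc1cc(Br)cc(OC)c1O | starting material
5 | 2-(4-bromo-2,6-dimethoxyphenoxy)-4,6-dimethoxybenzaldehyde | COc1cc(OC)c(C=O)c(Oc2c(OC)cc(Br)cc2OC)c1 | intermediate
6 | 2-hydroxy-4,6-dimethoxybenzaldehyde | COc1cc(O)c(C=O)c(OC)c1 | starting material
7 | 2-(benzyloxy)-4,6-dimethoxybenzaldehyde | COc1cc(OCc2ccccc2)c(C=O)c(OC)c1 | intermediate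
8 | 2-(benzyloxy)-4,6-dimethoxyphenyl formate | COc1cc(OCc2ccccc2)c(OC=O)c(OC)c1 | intermediate
9 | 2-(benzyloxy)-4,6-dimethoxyphenol | COc1cc(OCc2ccccc2)c(O)c(OC)c1 | intermediate
10 | 2-{4-[2-(benzyloxy)-4,6-dimethoxyphenoxy]-2,6-dimethoxyphenoxy}-4,6-dimethoxybenzaldehyde | COc1cc(OC)c(C=O)c(Oc2c(OC)cc(Oc3c(OC)cc(OC)cc3OCc3ccccc3)cc2OC)c1 | intermediate
11 | formate ester of phenol 12 | COc1cc(OC)c(OC=O)c(Oc2c(OC)cc(Oc3c(OC)cc(OC)cc3OCc3ccccc3)cc2OC)c1 | intermediate
12 | 2-{4-[2-(benzyloxy)-4,6-dimethoxyphenoxy]-2,6-dimethoxyphenoxy}-4,6-dimethoxyphenol | COc1cc(OC)c(O)c(Oc2c(OC)cc(Oc3c(OC)cc(OC)cc3OCc3ccccc3)cc2OC)c1 | intermediate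
13 | 1-iodo-3,5-dimethoxybenzene | COc1cc(I)cc(OC)c1 | starting material
14 | 1-(benzyloxy)-2-{4-[2-(3,5-dimethoxyphenoxy)-3,5-dimethoxyphenoxy]-3,5-dimethoxyphenoxy}-3,5-dimethoxybenzene | COc1cc(OC)cc(Oc2c(OC)cc(OC)cc2Oc2c(OC)cc(Oc3c(OC)cc(OC)cc3OCc3ccccc3)cc2OC)c1 | intermediate
15 | 2-{4-[2-(3,5-dimethoxyphenoxy)-3,5-dimethoxyphenoxy]-3,5-dimethoxyphenoxy}-3,5-dimethoxyphenol (ArOH) | COc1cc(OC)cc(Oc2c(OC)cc(OC)cc2Oc2c(OC)cc(Oc3c(OC)cc(OC)cc3O)cc2OC)c1 | intermediate
16 | methyl bromoacetate | COC(=O)CBr | starting material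
17 | methyl 2-(ArO)acetate | COc1cc(OC)cc(Oc2c(OC)cc(OC)cc2Oc2c(OC)cc(Oc3c(OC)cc(OC)cc3OCC(=O)OC)cc2OC)c1 | intermediate
18 | methyl acetoacetate | COC(=O)CC(C)=O | starting material
19 | methyl acetoacetate dianion (sodium lithium salt) | COC(=O)[CH-]C(=O)[CH2-].[Na+].[Li+] | intermediate
20 | methyl 6-(ArO)-3,5-dioxohexanoate | COc1cc(OC)cc(Oc2c(OC)cc(OC)cc2Oc2c(OC)cc(Oc3c(OC)cc(OC)cc3OCC(=O)CC(=O)CC(=O)OC)cc2OC)c1 | intermediate
21 | 2-(ArO)cyclohexane-1,3,5-trione | COc1cc(OC)cc(Oc2c(OC)cc(OC)cc2Oc2c(OC)cc(Oc3c(OC)cc(OC)cc3OC3C(=O)CC(=O)CC3=O)cc2OC)c1 | intermediate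
22 | 2-(ArO)benzene-1,3,5-triol (octamethyl ether of the target) | COc1cc(OC)cc(Oc2c(OC)cc(OC)cc2Oc2c(OC)cc(Oc3c(OC)cc(OC)cc3Oc3c(O)cc(O)cc3O)cc2OC)c1 | intermediate
23 | undeca-O-(dibromoboryl) derivative of the target | BrB(Br)Oc1cc(OB(Br)Br)cc(Oc2c(OB(Br)Br)cc(OB(Br)Br)cc2Oc2c(OB(Br)Br)cc(Oc3c(OB(Br)Br)cc(OB(Br)Br)cc3Oc3c(OB(Br)Br)cc(OB(Br)Br)cc3OB(Br)Br)cc2OB(Br)Br)c1 | intermediate
24 | target pentamer CNP0018313.0 | Oc1cc(O)cc(Oc2c(O)cc(O)cc2Oc2c(O)cc(Oc3c(O)cc(O)cc3Oc3c(O)cc(O)cc3O)cc2O)c1 | target

**Step count and risk**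

Total step count: 12. Longest linear sequence: 10 steps (1, 2, 5, 6, 7, 8, 9, 10, 11, 12).

Steps most likely to fail:

1. Step 11. The ring closure may be diverted into O-acylation (lactonisation to the 2-pyrone), into retro-Claisen fragmentation of the polycarbonyl chain by alkoxide, or may stall because C-6 is not deprotonated in the polyanion. The fallback gives up the de novo ring and sets out from phenol 15. Ullmann coupling with 2-iodo-1,3,5-trimethoxybenzene (CuI, 2,2,6,6-tetramethylheptane-3,5-dione, Cs2CO3, NMP, 130 °C) should give the undeca-O-methyl pentamer F1. Global demethylation with BBr3 in CH2Cl2, through the same borate 23, returns to the route at target 24. The coupling takes place at a doubly flanked aryl carbon, which is why it is held in reserve.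

2. Step 10. Proton transfer from the α-aryloxy ester to the dianion may replace acylation, and the diketo ester may lactonise during acidic work-up. The fallback sets out from ester 17 and builds the chain through a dioxinone. Saponification (LiOH, THF–H2O) gives (ArO)acetic acid F2, and 1,1'-carbonyldiimidazole in THF gives the acyl imidazole F3. Addition of F3 to the lithium dienolate of 2,2,6-trimethyl-4H-1,3-dioxin-4-one (LiHMDS, THF, −78 °C) gives 6-[3-(ArO)-2-oxopropyl]-2,2-dimethyl-4H-1,3-dioxin-4-one F4. Heating F4 in toluene–methanol (110 °C) expels acetone, and methanol traps the acylketene F5 under neutral conditions, which returns to the route at 20.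

3. Step 7. Coupling at a phenol flanked by a methoxy group and a bulky aryloxy group may be slow, so that reductive dehalogenation of 13 or oxidative degradation of the electron-rich phenoxide takes over. The fallback sets out from 12 and replaces the Cu(I)/aryl halide manifold by a Chan–Lam–Evans oxidative coupling with 3,5-dimethoxyphenylboronic acid (Cu(OAc)2, pyridine, 4 Å molecular sieves, CH2Cl2, rt, dry air). It returns to the route at 14 and makes no new compound.

**Further compounds**

F1 | step 11 | undeca-O-methyl ether of the target | COc1cc(OC)cc(Oc2c(OC)cc(OC)cc2Oc2c(OC)cc(Oc3c(OC)cc(OC)cc3Oc3c(OC)cc(OC)cc3OC)cc2OC)c1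
F2 | step 10 | 2-(ArO)acetic acid | COc1cc(OC)cc(Oc2c(OC)cc(OC)cc2Oc2c(OC)cc(Oc3c(OC)cc(OC)cc3OCC(=O)O)cc2OC)c1
F3 | step 10 | 1-[2-(ArO)acetyl]imidazole | COc1cc(OC)cc(Oc2c(OC)cc(OC)cc2Oc2c(OC)cc(Oc3c(OC)cc(OC)cc3OCC(=O)n3ccnc3)cc2OC)c1
F4 | step 10 | 6-[3-(ArO)-2-oxopropyl]-2,2-dimethyl-4H-1,3-dioxin-4-one | COc1cc(OC)cc(Oc2c(OC)cc(OC)cc2Oc2c(OC)cc(Oc3c(OC)cc(OC)cc3OCC(=O)CC3=CC(=O)OC(C)(C)O3)cc2OC)c1
F5 | step 10 | 6-(ArO)-3,5-dioxohex-1-en-1-one (acylketene) | COc1cc(OC)cc(Oc2c(OC)cc(OC)cc2Oc2c(OC)cc(Oc3c(OC)cc(OC)cc3OCC(=O)CC(=O)C=C=O)cc2OC)c1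
F0 | step 7 | none | none
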